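**Retrosynthetic overview**

1. The stilbene C=C is made last by Horner–Wadsworth–Emmons olefination of a C6 aldehyde on unit A; the six MOM ethers (acid) and the two aryl triflates (hydroxide) are then removed.
2. Each 2,3-trans-dihydrobenzofuran is cut across O1–C7a and C3a–C3 into a 3-alkoxyaryne and an (R,R)-trans-diaryl epoxide. The furan ring of unit B closes first (step 10); its C6 aldehyde is grown into the next epoxide, and the same aryne building block closes the furan ring of unit A (step 13).
3. Enabling feature: in ring B the C4 oxygen is ortho to C3a and meta to C7a, so on a C3a–C7a aryne it sends the epoxide oxygen to C7a and the carbanion to C3a. O1–C2–C3 is a trans-1,2-diaryl epoxide whose C3–O bond (3,5-dioxygenated aryl) is made the weak one by masking the para oxygen of the C2 aryl as a triflate.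
4. All benzene rings are bought; the four stereocentres come from two Shi epoxidations.

Key step: step 10

Remark on the chemistry: both dihydrofuran rings of the target are 2,3-trans with (2S,3S) configuration. Benzofuran numbering (O1, C2, C3, C3a, C4 to C7, C7a) is used for both; unit A carries the styryl group and unit B the 3,5-dihydroxyphenyl group.

**Route**

Step 1
Reactants: 1 4-bromo-3,5-dimethoxybenzaldehyde
Product: 2 4-bromo-3,5-dihydroxybenzaldehyde
Conditions: BBr3, CH2Cl2, −78 → 23 °C; then H2O
Reagents that add atoms: none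
Why: Lewis-acid cleavage of aryl methyl ethers by boron tribromide should free both phenols while the aldehyde and the aryl bromide are untouched.

Step 2
Reactants: 2 4-bromo-3,5-dihydroxybenzaldehyde
Product: 3 2-bromo-5-(dimethoxymethyl)benzene-1,3-diol
Conditions: HC(OMe)3, MeOH, TsOH·H2O (cat.), 23 °C; then Et3N
Reagents that add atoms: trimethyl orthoformate, COC(OC)OC
Why: Acid-catalysed acetalisation with the orthoformate as water scavenger should mask the aldehyde for the organolithium and aryne steps.

Step 3
Reactants: 3 2-bromo-5-(dimethoxymethyl)benzene-1,3-diol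
Product: 4 2-bromo-5-(dimethoxymethyl)-3-(methoxymethoxy)phenol
Conditions: MOMCl (1.0 equiv), iPr2NEt, CH2Cl2–DMF, 0 °C
Reagents that add atoms: chloromethyl methyl ether, COCCl
Why: Williamson-type O-alkylation of one of two equivalent phenols should give the mono-ether statistically; bis-ether and recovered diol are separated and the diol is recycled.

Step 4
Reactants: 4 2-bromo-5-(dimethoxymethyl)-3-(methoxymethoxy)phenol
Product: 7 5-(dimethoxymethyl)-3-(methoxymethoxy)-2-(trimethylsilyl)phenyl trifluoromethanesulfonate, via aryl silyl ether 5 (not isolated), via lithium phenolate 6 (not isolated)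
Conditions: (Me3Si)2NH, THF, 65 °C, evaporate; n-BuLi, THF, −78 °C; PhNTf2, −78 → 23 °C
Reagents that add atoms: hexamethyldisilazane, C[Si](C)(C)N[Si](C)(C)C; N-phenylbis(trifluoromethanesulfonimide), O=S(=O)(N(c1ccccc1)S(=O)(=O)C(F)(F)F)C(F)(F)F
Why: O-silylation, bromine–lithium exchange and anionic 1,3 O-to-C silyl migration (retro-Brook rearrangement) should place silicon between the two oxygens, and triflation of the released phenolate gives a Kobayashi-type aryne precursor.

Step 5
Reactants: 8 4-methylphenyl trifluoromethanesulfonate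
Product: 9 4-(bromomethyl)phenyl trifluoromethanesulfonate
Conditions: NBS, AIBN (cat.), PhCF3, 85 °C
Reagents that add atoms: N-bromosuccinimide, O=C1CCC(=O)N1Br
Why: Wohl–Ziegler radical bromination should functionalise the only benzylic position; the aryl triflate is inert to radicals.

Step 6
Reactants: 9 4-(bromomethyl)phenyl trifluoromethanesulfonate
Product: 10 diethyl {[4-(trifluoromethanesulfonyloxy)phenyl]methyl}phosphonate
Conditions: P(OEt)3, neat, 140 °C
Reagents that add atoms: triethyl phosphite, CCOP(OCC)OCC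
Why: The Michaelis–Arbuzov reaction of a primary benzylic bromide should give the phosphonate that serves both triflate-bearing olefinations.

Step 7
Reactants: 11 3,5-dihydroxybenzaldehyde
Product: 12 3,5-bis(methoxymethoxy)benzaldehyde
Conditions: MOMCl, iPr2NEt, CH2Cl2, 0 → 23 °C
Reagents that add atoms: chloromethyl methyl ether, COCCl
Why: Exhaustive O-alkylation should protect both phenols as base-stable, fluoride-stable MOM ethers.

Step 8
Reactants: 12 3,5-bis(methoxymethoxy)benzaldehyde; 10 diethyl {[4-(trifluoromethanesulfonyloxy)phenyl]methyl}phosphonate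
Product: 13 4-{(E)-2-[3,5-bis(methoxymethoxy)phenyl]ethenyl}phenyl trifluoromethanesulfonate
Conditions: NaH, 15-crown-5 (cat.), THF, 0 → 23 °C
Reagents that add atoms: none
Why: Horner–Wadsworth–Emmons olefination with a benzylic phosphonate should give the E-stilbene selectively, and the aryl triflate tolerates the non-nucleophilic base.

Step 9
Reactants: 13 4-{(E)-2-[3,5-bis(methoxymethoxy)phenyl]ethenyl}phenyl trifluoromethanesulfonate
Product: 14 4-{(2R,3R)-3-[3,5-bis(methoxymethoxy)phenyl]oxiran-2-yl}phenyl trifluoromethanesulfonate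
Conditions: D-fructose-derived Shi ketone (0.3 equiv), KHSO5 (as 2KHSO5·KHSO4·K2SO4), K2CO3, Bu4NHSO4, MeCN–CH2(OMe)2–aq. Na2B4O7 buffer, 0 °C
Reagents that add atoms: potassium peroxymonosulfate, [K+].[O-]S(=O)(=O)OO
Why: Shi asymmetric epoxidation should deliver oxygen from the chiral dioxirane through a spiro transition state to the face that gives the (R,R)-epoxide from an E-stilbene, and the triflate makes the product stable to acid.

Step 10
Reactants: 7 5-(dimethoxymethyl)-3-(methoxymethoxy)-2-(trimethylsilyl)phenyl trifluoromethanesulfonate; 14 4-{(2R,3R)-3-[3,5-bis(methoxymethoxy)phenyl]oxiran-2-yl}phenyl trifluoromethanesulfonate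
Product: 17 4-{(2S,3S)-3-[3,5-bis(methoxymethoxy)phenyl]-6-formyl-4-(methoxymethoxy)-2,3-dihydro-1-benzofuran-2-yl}phenyl trifluoromethanesulfonate, via aryne 15 (not isolated), via dimethyl acetal 16 (not isolated)
Conditions: CsF, MeCN–toluene (1:3), 23 °C, slow addition of 7; then PPTS, acetone–H2O, 40 °C
Reagents that add atoms: water, O
Why: Proposed new method: fluoride removes the silyl group of 7 and triflate leaves to give aryne 15; the oxirane oxygen of 14 adds to the aryne carbon meta to the MOM ether (the future C7a), and the aryl anion thus placed at the future C3a captures the benzylic carbon bearing the 3,5-bis(methoxymethoxy)phenyl group as its C–O bond ionises, so that O1–C7a and C3a–C3 form in one operation (aryne σ-insertion into an epoxide C–O bond, a formal [3+2] annulation). The closest known reaction type is the insertion of benzyne into the benzylic C–O bond of styrene oxide to give a 2,3-dihydrobenzofuran; applying it to a 1,2-diaryl epoxide with a choice between two benzylic C–O bonds is the new element. The furan ring closes by collapse of the aryl anion onto the opening oxiranium carbon, formally a 5-endo-tet event that cannot be a backside displacement and should therefore run as a front-side, ion-pair (SN1-like) recombination. C2 keeps the configuration set by the Shi epoxidation because its C–O bond is never broken, and C3 is set trans to the C2 aryl: front-side collapse with retention turns the trans-epoxide into the 2,3-trans ring, and a benzylic cation free to rotate would close anti to the C2 aryl to the same isomer. Three selectivities are needed: orientation on the aryne is secured by the inductively withdrawing C4 alkoxy group (distorted aryne, nucleophile at the distal carbon), the choice of C–O bond by the para-triflate that destabilises positive charge at C2 while the meta ethers leave C3 the better cation, and chemoselectivity by the absence of any other nucleophile (MOM ethers, acetal and triflate are inert to CsF and to the aryne). Acetal 16 is then hydrolysed in the same flask by mild acid that leaves the aryl MOM ethers intact.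

Step 11
Reactants: 17 4-{(2S,3S)-3-[3,5-bis(methoxymethoxy)phenyl]-6-formyl-4-(methoxymethoxy)-2,3-dihydro-1-benzofuran-2-yl}phenyl trifluoromethanesulfonate; 10 diethyl {[4-(trifluoromethanesulfonyloxy)phenyl]methyl}phosphonate
Product: 18 4-{(2S,3S)-3-[3,5-bis(methoxymethoxy)phenyl]-4-(methoxymethoxy)-6-[(E)-2-{4-[(trifluoromethanesulfonyl)oxy]phenyl}ethenyl]-2,3-dihydro-1-benzofuran-2-yl}phenyl trifluoromethanesulfonate
Conditions: NaH, 15-crown-5 (cat.), THF, 0 → 23 °C
Reagents that add atoms: none
Why: Horner–Wadsworth–Emmons olefination should give the E-alkene; neither dihydrofuran stereocentre is acidic enough to be touched by the phosphonate anion.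

Step 12
Reactants: 18 the E-stilbene bis(triflate) of step 11
Product: 19 4-{(2S,3S)-3-[3,5-bis(methoxymethoxy)phenyl]-4-(methoxymethoxy)-6-[(2R,3R)-3-{4-[(trifluoromethanesulfonyl)oxy]phenyl}oxiran-2-yl]-2,3-dihydro-1-benzofuran-2-yl}phenyl trifluoromethanesulfonate
Conditions: D-fructose-derived Shi ketone (0.3 equiv), KHSO5 (as 2KHSO5·KHSO4·K2SO4), K2CO3, Bu4NHSO4, MeCN–CH2(OMe)2–aq. Na2B4O7 buffer, 0 °C
Reagents that add atoms: potassium peroxymonosulfate, [K+].[O-]S(=O)(=O)OO
Why: Shi asymmetric epoxidation under reagent control should again give the (R,R)-epoxide, the stereocentres of unit B being too remote to interfere.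

Step 13
Reactants: 7 5-(dimethoxymethyl)-3-(methoxymethoxy)-2-(trimethylsilyl)phenyl trifluoromethanesulfonate; 19 the (2R,3R)-epoxide of step 12
Product: 21 unit A 6-carbaldehyde (2S,3S)-6-formyl-4-(methoxymethoxy)-2-[4-(trifluoromethanesulfonyloxy)phenyl]-2,3-dihydro-1-benzofuran bearing at C3 the (2S,3S)-3-[3,5-bis(methoxymethoxy)phenyl]-4-(methoxymethoxy)-2-[4-(trifluoromethanesulfonyloxy)phenyl]-2,3-dihydro-1-benzofuran-6-yl group of unit B, via dimethyl acetal 20 (not isolated)
Conditions: CsF, MeCN–toluene (1:3), 23 °C, slow addition of excess 7; then PPTS, acetone–H2O, 40 °C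
Reagents that add atoms: water, O
Why: Proposed new method: fluoride releases from 7 the same transient aryne that is numbered 15 at step 10, and it should undergo the same σ-insertion into a benzylic epoxide C–O bond (closest known type: benzyne insertion into the C–O bond of styrene oxide), here on epoxide 19, whose C3 carries the 3,5-dioxygenated, para-alkylated ring B (the better cation) and whose C2 carries the triflate-deactivated aryl, so that O1–C7a and C3a–C3 of unit A should close with retention at C3 to the 2,3-trans (2S,3S) ring before acetal 20 is hydrolysed in the same flask.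

Step 14
Reactants: 22 2,4-dihydroxybenzaldehyde
Product: 23 2,4-bis(methoxymethoxy)benzaldehyde
Conditions: MOMCl, iPr2NEt, CH2Cl2, 0 → 40 °C
Reagents that add atoms: chloromethyl methyl ether, COCCl
Why: O-alkylation of both phenols (the hydrogen-bonded ortho one needs excess reagent and warming) should give the bis-MOM ether.

Step 15
Reactants: 23 2,4-bis(methoxymethoxy)benzaldehyde
Product: 24 [2,4-bis(methoxymethoxy)phenyl]methanol
Conditions: NaBH4, MeOH, 0 °C
Reagents that add atoms: none
Why: Borohydride reduction of the aldehyde should give the benzylic alcohol cleanly.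

Step 16
Reactants: 24 [2,4-bis(methoxymethoxy)phenyl]methanol
Product: 25 diethyl {[2,4-bis(methoxymethoxy)phenyl]methyl}phosphonate
Conditions: P(OEt)3, ZnI2, THF, 66 °C
Reagents that add atoms: triethyl phosphite, CCOP(OCC)OCC
Why: The zinc iodide-mediated one-flask Michaelis–Arbuzov-type conversion of electron-rich benzylic alcohols should give the phosphonate without isolating a labile benzylic halide and is compatible with aryl MOM ethers.

Step 17
Reactants: 21 unit A 6-carbaldehyde of step 13; 25 diethyl {[2,4-bis(methoxymethoxy)phenyl]methyl}phosphonate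
Product: 26 hexakis(methoxymethyl) ether bis(triflate) of the target, with the (E)-2-[2,4-bis(methoxymethoxy)phenyl]ethenyl group at C6 of unit A
Conditions: NaH, 15-crown-5 (cat.), THF, 0 → 40 °C
Reagents that add atoms: none
Why: Horner–Wadsworth–Emmons olefination should install the E-stilbene and with it the complete carbon skeleton.

Step 18
Reactants: 26 hexakis(methoxymethyl) ether bis(triflate) of the target
Product: 27 bis(triflate) of the target, with six free phenols and both 4-hydroxyphenyl oxygens still as trifluoromethanesulfonates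
Conditions: HCl (3 M aq.), MeOH–THF, 40 °C
Reagents that add atoms: none
Why: Acid-catalysed acetal exchange should remove all six MOM ethers as dimethoxymethane, while the two triflates keep both C2 aryl groups electron-poor so that the benzylic C2–O bonds of the dihydrofuran rings do not ionise.

Step 19
Reactants: 27 bis(triflate) of the target
Product: 28 the target, CNP0186204.1
Conditions: Et4NOH (aq.), 1,4-dioxane, degassed, under argon, 23 °C; then AcOH
Reagents that add atoms: none
Why: Hydroxide attacks sulfur of the aryl triflates (sulfonate ester S–O cleavage) and should release the two para-phenols without touching any stereocentre.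

**Compound list**

1 | 4-bromo-3,5-dimethoxybenzaldehyde | COc1cc(C=O)cc(OC)c1Br | starting material
2 | 4-bromo-3,5-dihydroxybenzaldehyde | O=Cc1cc(O)c(Br)c(O)c1 | intermediate
3 | 2-bromo-5-(dimethoxymethyl)benzene-1,3-diol | COC(OC)c1cc(O)c(Br)c(O)c1 | intermediate
4 | 2-bromo-5-(dimethoxymethyl)-3-(methoxymethoxy)phenol | COCOc1cc(C(OC)OC)cc(O)c1Br | intermediate
5 | [2-bromo-5-(dimethoxymethyl)-3-(methoxymethoxy)phenoxy]trimethylsilane | COCOc1cc(C(OC)OC)cc(O[Si](C)(C)C)c1Br | intermediate
6 | lithium 5-(dimethoxymethyl)-3-(methoxymethoxy)-2-(trimethylsilyl)phenolate | COCOc1cc(C(OC)OC)cc([O-])c1[Si](C)(C)C.[Li+] | intermediate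
7 | 5-(dimethoxymethyl)-3-(methoxymethoxy)-2-(trimethylsilyl)phenyl trifluoromethanesulfonate | COCOc1cc(C(OC)OC)cc(OS(=O)(=O)C(F)(F)F)c1[Si](C)(C)C | intermediate
8 | 4-methylphenyl trifluoromethanesulfonate | Cc1ccc(OS(=O)(=O)C(F)(F)F)cc1 | starting material
9 | 4-(bromomethyl)phenyl trifluoromethanesulfonate | BrCc1ccc(OS(=O)(=O)C(F)(F)F)cc1 | intermediate
10 | diethyl {[4-(trifluoromethanesulfonyloxy)phenyl]methyl}phosphonate | CCOP(=O)(Cc1ccc(OS(=O)(=O)C(F)(F)F)cc1)OCC | intermediate
11 | 3,5-dihydroxybenzaldehyde | O=Cc1cc(O)cc(O)c1 | starting material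
12 | 3,5-bis(methoxymethoxy)benzaldehyde | COCOc1cc(C=O)cc(OCOC)c1 | intermediate
13 | 4-{(E)-2-[3,5-bis(methoxymethoxy)phenyl]ethenyl}phenyl trifluoromethanesulfonate | COCOc1cc(/C=C/c2ccc(OS(=O)(=O)C(F)(F)F)cc2)cc(OCOC)c1 | intermediate
14 | 4-{(2R,3R)-3-[3,5-bis(methoxymethoxy)phenyl]oxiran-2-yl}phenyl trifluoromethanesulfonate | O1[C@H](c2ccc(OS(=O)(=O)C(F)(F)F)cc2)[C@H]1c1cc(OCOC)cc(OCOC)c1 | intermediate
15 | 5-(dimethoxymethyl)-3-(methoxymethoxy)benzyne (formal triple bond between the former C–OTf and C–Si carbons) | COC(OC)C1=CC#CC(OCOC)=C1 | intermediate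
16 | 4-{(2S,3S)-3-[3,5-bis(methoxymethoxy)phenyl]-6-(dimethoxymethyl)-4-(methoxymethoxy)-2,3-dihydro-1-benzofuran-2-yl}phenyl trifluoromethanesulfonate | COC(OC)c1cc(OCOC)c2c(c1)O[C@H](c1ccc(OS(=O)(=O)C(F)(F)F)cc1)[C@H]2c1cc(OCOC)cc(OCOC)c1 | intermediate
17 | 4-{(2S,3S)-3-[3,5-bis(methoxymethoxy)phenyl]-6-formyl-4-(methoxymethoxy)-2,3-dihydro-1-benzofuran-2-yl}phenyl trifluoromethanesulfonate | O=Cc1cc(OCOC)c2c(c1)O[C@H](c1ccc(OS(=O)(=O)C(F)(F)F)cc1)[C@H]2c1cc(OCOC)cc(OCOC)c1 | intermediate
18 | E-stilbene bis(triflate): unit B of 17 with C6 carrying (E)-2-[4-(trifluoromethanesulfonyloxy)phenyl]ethenyl | FC(F)(F)S(=O)(=O)Oc1ccc(/C=C/c2cc(OCOC)c3c(c2)O[C@H](c2ccc(OS(=O)(=O)C(F)(F)F)cc2)[C@H]3c2cc(OCOC)cc(OCOC)c2)cc1 | intermediate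
19 | (2R,3R)-epoxide of 18 (trans-oxirane between C6 of unit B and the 4-triflyloxyphenyl group) | FC(F)(F)S(=O)(=O)Oc1ccc([C@H]2O[C@@H]2c2cc(OCOC)c3c(c2)O[C@H](c2ccc(OS(=O)(=O)C(F)(F)F)cc2)[C@H]3c2cc(OCOC)cc(OCOC)c2)cc1 | intermediate
20 | unit A dimethyl acetal: (2S,3S)-6-(dimethoxymethyl)-4-(methoxymethoxy)-2-[4-(triflyloxy)phenyl]-2,3-dihydro-1-benzofuran with unit B (as in 16, attached through its C6) at C3 | FC(F)(F)S(=O)(=O)Oc1ccc([C@H]2Oc3cc(C(OC)OC)cc(OCOC)c3[C@@H]2c2cc(OCOC)c3c(c2)O[C@H](c2ccc(OS(=O)(=O)C(F)(F)F)cc2)[C@H]3c2cc(OCOC)cc(OCOC)c2)cc1 | intermediate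
21 | unit A 6-carbaldehyde (20 with CHO in place of the acetal) | FC(F)(F)S(=O)(=O)Oc1ccc([C@H]2Oc3cc(C=O)cc(OCOC)c3[C@@H]2c2cc(OCOC)c3c(c2)O[C@H](c2ccc(OS(=O)(=O)C(F)(F)F)cc2)[C@H]3c2cc(OCOC)cc(OCOC)c2)cc1 | intermediate
22 | 2,4-dihydroxybenzaldehyde | O=Cc1ccc(O)cc1O | starting material
23 | 2,4-bis(methoxymethoxy)benzaldehyde | COCOc1ccc(C=O)c(OCOC)c1 | intermediate
24 | [2,4-bis(methoxymethoxy)phenyl]methanol | COCOc1ccc(CO)c(OCOC)c1 | intermediate
25 | diethyl {[2,4-bis(methoxymethoxy)phenyl]methyl}phosphonate | CCOP(=O)(Cc1ccc(OCOC)cc1OCOC)OCC | intermediate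
26 | hexakis(methoxymethyl) ether bis(triflate) of the target | FC(F)(F)S(=O)(=O)Oc1ccc([C@H]2Oc3cc(/C=C/c4ccc(OCOC)cc4OCOC)cc(OCOC)c3[C@@H]2c2cc(OCOC)c3c(c2)O[C@H](c2ccc(OS(=O)(=O)C(F)(F)F)cc2)[C@H]3c2cc(OCOC)cc(OCOC)c2)cc1 | intermediate
27 | bis(triflate) of the target (six free phenols) | FC(F)(F)S(=O)(=O)Oc1ccc([C@H]2Oc3cc(/C=C/c4ccc(O)cc4O)cc(O)c3[C@@H]2c2cc(O)c3c(c2)O[C@H](c2ccc(OS(=O)(=O)C(F)(F)F)cc2)[C@H]3c2cc(O)cc(O)c2)cc1 | intermediate
28 | CNP0186204.1 | Oc1ccc([C@H]2Oc3cc(/C=C/c4ccc(O)cc4O)cc(O)c3[C@@H]2c2cc(O)c3c(c2)O[C@H](c2ccc(O)cc2)[C@H]3c2cc(O)cc(O)c2)cc1 | target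

**Step count and risks**

Total steps: 19. Longest linear sequence: 11 steps (1, 2, 3, 4, 10, 11, 12, 13, 17, 18, 19; the path from 8 through steps 5, 6, 8, 9 is equally long).

Steps most likely to fail:

1. Step 10 (Proposed new method). The hindered, weakly nucleophilic oxirane oxygen may not intercept the aryne before it is consumed by fluoride, solvent or itself. The oxiranium zwitterion may also be protonated or undergo a hydride shift instead of collapsing, and cleavage of the other C–O bond would give the regioisomeric ring. Fallback with known chemistry (ortho-quinone methide plus sulfur ylide, a [4+1] annulation that builds O1–C2 and C2–C3 instead): it sets out from 4, 12 and 9. Deprotonation and bromine–lithium exchange of 4 (n-BuLi, 2.2 equiv, THF, −78 °C) and addition to aldehyde 12 should give 2-{[3,5-bis(methoxymethoxy)phenyl](hydroxy)methyl}-5-(dimethoxymethyl)-3-(methoxymethoxy)phenol F1. Bromide 9 and tetrahydrothiophene give 1-{[4-(trifluoromethanesulfonyloxy)phenyl]methyl}thiolan-1-ium bromide F2. With Cs2CO3 in MeCN at 40 °C, F1 should lose water to the ortho-quinone methide F3, which the ylide from F2 traps by conjugate addition and ring closure with loss of tetrahydrothiophene, giving the racemic 2,3-trans acetal F4. Preparative HPLC on a chiral stationary phase separates the (2S,3S)-enantiomer, which is 16; the route is rejoined at 16, hydrolysed to 17 as in step 10.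

2. Step 13 (Proposed new method). The same interception and collapse problems apply, now on a valuable late epoxide that cannot be used in excess, so aryne self-consumption may dominate. Fallback with known chemistry: it sets out from 4 and 17. The dianion of 4 (n-BuLi, THF, −78 °C) adds to aldehyde 17 to give the ortho-hydroxybenzhydrol F5 (mixture of carbinol epimers). With Cs2CO3 and the sulfonium salt F2 in MeCN, F5 should form the ortho-quinone methide F6, and [4+1] annulation gives the two 2,3-trans diastereomers at unit A: the wanted acetal 20 and its (2R,3R)-unit-A diastereomer F7, separable on silica. The route is rejoined at 20, hydrolysed to 21 as in step 13.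

3. Step 19. In strong base the free polyphenolate may degrade by air oxidation and by reversible retro-oxa-Michael opening of the dihydrofuran rings once the para-oxidophenyl groups are unveiled. Fallback that changes the order of unmasking: it sets out from 26. Et4NOH in dioxane cleaves both triflates on the fully MOM-protected, oxidation-resistant substrate to give the bis-phenol hexakis(methoxymethyl) ether F8. Mild acid (HCl, MeOH–THF, 23 °C) then removes the MOM ethers and the route is rejoined at 28.

**Further compounds**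

F1 | step 10 | 2-{[3,5-bis(methoxymethoxy)phenyl](hydroxy)methyl}-5-(dimethoxymethyl)-3-(methoxymethoxy)phenol | COCOc1cc(C(OC)OC)cc(O)c1C(O)c1cc(OCOC)cc(OCOC)c1
F2 | step 10 | 1-{[4-(trifluoromethanesulfonyloxy)phenyl]methyl}thiolan-1-ium bromide | FC(F)(F)S(=O)(=O)Oc1ccc(C[S+]2CCCC2)cc1.[Br-]
F3 | step 10 | ortho-quinone methide from F1: 6-{[3,5-bis(methoxymethoxy)phenyl]methylidene}-3-(dimethoxymethyl)-5-(methoxymethoxy)cyclohexa-2,4-dien-1-one | O=C1C=C(C(OC)OC)C=C(OCOC)C1=Cc1cc(OCOC)cc(OCOC)c1
F4 | step 10 | racemic 2,3-trans acetal (1:1 mixture of 16 and its (2R,3R)-enantiomer) | COC(OC)c1cc(OCOC)c2c(c1)O[C@H](c1ccc(OS(=O)(=O)C(F)(F)F)cc1)[C@H]2c1cc(OCOC)cc(OCOC)c1.COC(OC)c1cc(OCOC)c2c(c1)O[C@@H](c1ccc(OS(=O)(=O)C(F)(F)F)cc1)[C@@H]2c1cc(OCOC)cc(OCOC)c1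
F5 | step 13 | ortho-hydroxybenzhydrol from 4 and 17 (carbinol epimers) | COCOc1cc(C(OC)OC)cc(O)c1C(O)c1cc(OCOC)c2c(c1)O[C@H](c1ccc(OS(=O)(=O)C(F)(F)F)cc1)[C@H]2c1cc(OCOC)cc(OCOC)c1
F6 | step 13 | ortho-quinone methide from F5 | O=C1C=C(C(OC)OC)C=C(OCOC)C1=Cc1cc(OCOC)c2c(c1)O[C@H](c1ccc(OS(=O)(=O)C(F)(F)F)cc1)[C@H]2c1cc(OCOC)cc(OCOC)c1
F7 | step 13 | diastereomer of 20 with (2R,3R) configuration in unit A | FC(F)(F)S(=O)(=O)Oc1ccc([C@@H]2Oc3cc(C(OC)OC)cc(OCOC)c3[C@H]2c2cc(OCOC)c3c(c2)O[C@H](c2ccc(OS(=O)(=O)C(F)(F)F)cc2)[C@H]3c2cc(OCOC)cc(OCOC)c2)cc1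
F8 | step 19 | hexakis(methoxymethyl) ether of the target with both 4-hydroxyphenyl groups free | Oc1ccc([C@H]2Oc3cc(/C=C/c4ccc(OCOC)cc4OCOC)cc(OCOC)c3[C@@H]2c2cc(OCOC)c3c(c2)O[C@H](c2ccc(O)cc2)[C@H]3c2cc(OCOC)cc(OCOC)c2)cc1
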